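Conventions used throughout: rings A, B and C are the benzo ring, the aryl ring and the pyranone ring of the flavanone half; rings D, E and F are the corresponding rings of the flavone half, whose atoms carry the suffix f (C8f, O7f).

## The problem

Compound 24 is a naringenin unit joined through its sp3 carbon C3 to C8f of an apigenin unit, with a hydrogen sulfate on O7f. The C3–C8f bond is the crux: it links a tertiary, enolisable carbon to an aryl carbon flanked by O7f and by the ring F oxygen, so it is hindered and not open to simple enolate chemistry. There are two stereocentres, C2 (R) and C3 (S), trans on ring C. C3 is alpha to the C4 ketone and benzylic, so it epimerises easily and settles trans to whatever C2 dictates. C2 can only be lost by ring opening or, before ring C exists, by retro-aldol cleavage, so the absolute configuration must be set at C2 under catalyst control and then kept away from strong base. Six phenolic oxygens are present and only O7f is sulfated, so O7f needs a protecting group of its own; the aryl sulfate is acid-labile, which forces late sulfation and a neutral final deprotection. The flavone carbonyl is an electrophile towards organometallics, and the flavanone opens to a chalcone under base. The enabling feature is that C2 and C3 are adjacent carbons needing ring B and the C4 acyl carbon respectively, and that C2 also carries O1, for which a carbon–boron bond can stand in. The C2–C3 unit can therefore be an (E)-vinylboronate already attached to C8f, so that the hindered C3–C8f bond is made as an ordinary aryl–alkyne bond before any stereocentre exists.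

## Retrosynthesis

**Sulfate and benzyl ethers (24 from 23, 23 from 22).** The five O–benzyl bonds and the O–S bond are cut first. Benzyl is chosen over methyl or silyl ethers because hydrogenolysis is neutral and leaves an aryl sulfate salt intact, whereas Lewis-acid dealkylation or fluoride and base would not fit the sulfate or the earlier carbonate steps. The precursor 22 has a single free phenol. The forward steps must sulfate a hindered phenol and then debenzylate without touching the ring F alkene or the benzylic C2–O1 bond.

**Unmasking O7f (22 from 21).** The O7f acetal bond is cut. A methoxymethyl ether is orthogonal to benzyl, survives organolithium, carbonate and peroxide, and is removed by mild acid that a trans flavanone tolerates.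

**Ring C (21 from 20).** The O1–C8a bond is cut, to be formed by displacement of a fluoride ortho to the C4 ketone. The neighbouring cut at O1–C2 (a ring A phenol displacing an activated alcohol) would invert or scramble C2 and would need a further orthogonal phenol protecting group. Cutting at C8a lets the oxygen on C2 keep its configuration. The precursor 20 is an open-chain anti aldol; the forward closure has to be faster than retro-aldol cleavage.

**Oxygen on C2 (20 from 19).** The C2–O bond is traced to a C2–B bond, since peroxide oxidation of a secondary boronic ester proceeds with retention.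

**Key cut (19 from 10, 17 and 15).** Both C3–C4 and the bond from C2 to ring B are cut in one operation, giving the vinylboronate 10, the aryllithium 17 and the acid chloride 15. An aldol cut at C2–C3 would require the C3–C8f bond to be made by arylation of a hindered ketone and then an absolutely controlled aldol of that ketone. Conjugate addition of ring B to a 3-aryl chromone has no precedent on a trisubstituted alkene. The conjunctive cut gives three achiral pieces, none with a stereocentre, and the relative configuration comes from a stereospecific anti addition to an (E)-alkene. The forward reaction must form the boron ate complex in the presence of the flavone carbonyl, favour metallate shift over direct transmetallation, and select one alkene face.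

**Vinylboronate (10 from 9, 9 from 7).** The C–B bond is cut to the terminal alkyne 9 (hydroboration), and the C8f–C(sp) bond to the iodide 7 (alkynylation of an aryl iodide). An sp carbon is the smallest partner that can be coupled at this di-ortho-substituted position.

**Ring D functionalisation and the unique group on O7 (7 from 6, 6 from 4, 4 from 3, 3 from 2, 2 from 1).** The C8–I bond is cut to the fully O-alkylated flavone 6, because 5,7-dialkoxyflavones take electrophiles at C8 while 5-hydroxyflavones take them at C6. O7 is distinguished through triacetate 2: thiolysis removes only the 7-O-acetyl group to give 3, O7 is capped as the methoxymethyl ether 4, and the two remaining acetates are exchanged for benzyl ethers. This is longer than a direct mono-alkylation of apigenin 1, but the direct route cannot reliably tell O7 from O4' of ring E.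

**Acyl and aryl donors (15 from 14, 14 from 13, 13 from 12, 12 from 11; 17 from 16).** The acid chloride is traced through acid 14 and aldehyde 13 to a formylation of 5-fluororesorcinol 11, which puts the carbonyl between fluorine and one hydroxyl. The aryllithium 17 comes from bromide 16 by halogen–lithium exchange.

## Roads not taken

Alternative 1: The cut removes ring F: C4af–C4f, C4f–C3f and O1f–C2f are broken. This leaves the iodophenol A2, in which the flavanone with both stereocentres already carries a phloroglucinol-type ring D on C3, and the ring E alkyne A3. In the forward direction a palladium-catalysed carbonylative alkynylation of the aryl iodide of A2 with A3 gives an ynone, and the neighbouring phenol adds 6-endo to give A1 with a free O7f hydroxyl.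
- Merits: the reaction type is firmly established. Ring D of A2 is locally symmetric before iodination, so either ortho hydroxyl leads to the same flavone, and the hydroxyl left over is exactly the sulfation site.
- Weak points: the step does not address the hindered C3–C8f bond or the C2/C3 stereocentres, which must already exist in A2. The ynone can also close 5-exo to an aurone. Amine base and heat under carbonylation conditions act on a flavanone whose C3 is enolisable and whose ring C opens under base.
- Comparison: this road is better in the end game, since O7f is differentiated by construction where the chosen plan spends steps 1 to 4 on it, and its key step has firmer precedent than step 12. Against this, the chosen plan makes the hindered bond on a stereocentre-free flavone and creates C2 and C3 in the key step itself, whereas Alternative 1 moves that problem into the preparation of A2.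

Alternative 2: The cut is at C3–C8f and C2–C3 together. A dirhodium carboxylate catalyst turns the ring A diazo ketone A5 into a carbenoid, the electron-rich triether A6 attacks it through the position between its two acetal oxygens, and the resulting enol is trapped by aldehyde A7 under a chiral phosphoric acid to give the anti aldol A4.
- Merits: three simple achiral pieces, the oxidation level of 20 without a boron oxidation, no organolithium, and the hindered bond formed by an electrophilic substitution that electron-rich arenes favour.
- Weak points: acceptor-only carbenoids from terminal diazo ketones dimerise and insert unselectively, and proton transfer to the plain arylation product competes with aldol trapping. Relative and absolute configuration both rest on how the catalysts organise a transient enol, with no stereospecific element. Ring D of A4 is still a phloroglucinol triether, so ring F must be built afterwards in four or more steps on a retro-aldol-prone intermediate, with the two oxygens ortho to C8f still to be told apart.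
- Comparison: Alternative 2 is more convergent at the stereo-defining step and starts from cheaper materials. The chosen plan sets against it a flavone bought ready-made as 1, a relative configuration that follows from alkene geometry, and only five steps after the key step.

Alternative 3: The cut goes through ring D: C5f–C6f, C7f–C8f, C5f–C4af and, by migration, C3–C8f. Irradiation of the pyranonyl diazo ketone A9 induces a Wolff rearrangement in which the side chain migrates to the carbene carbon. The ketene adds the silyloxyalkyne A10 to give a cyclobutenone, which opens (4π) and closes onto the pyranone double bond (6π) to give flavone A8 after tautomerisation.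
- Merits: ring D is assembled with O5f and O7f differentiated by construction, with no electrophilic substitution or cross-coupling at a hindered position.
- Weak points: A8 carries only a two-carbon silyloxyethyl arm, so ring B, the C4 acyl carbon, O1 and both stereocentres all remain to be introduced and still call for an asymmetric method. A9 needs a multistep synthesis ending in a diazo transfer. The pyranone chromophore competes for light, and the 6π closure uses a cross-conjugated pyranone alkene in place of a simple vinyl group.
- Comparison: for the ring D substitution pattern alone this is the more controlled road, and the chosen plan must accept a protecting-group sequence and a regioselective iodination in its place. It contributes nothing to C2 and C3, however, and would be the longest overall; the chosen plan takes rings D to F from 1 and spends its key step on the stereocentres.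

Key step: step 12

Assumption: the target is drawn as the free aryl hydrogen sulfate; the sulfate is carried as its sodium salt 23 and protonated only in the last operation, and in practice the compound would be stored as the salt.

Remark on names: Fl stands for the 5-(benzyloxy)-2-[4-(benzyloxy)phenyl]-7-(methoxymethoxy)-4-oxo-4H-chromen-8-yl group, the protected flavone attached through C8f.

## Route

Step 1
Reactants: 1 apigenin
Product: 2 apigenin 5,7,4'-triacetate
Conditions: Ac2O, pyridine, DMAP (cat.), 50 °C
Reagents that add atoms: acetic anhydride, CC(=O)OC(C)=O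
Why: Exhaustive O-acylation of phenols; DMAP and warming bring in the hydrogen-bonded 5-hydroxyl. The triacetate sets up the differentiation of O7.

Step 2
Reactants: 2 apigenin 5,7,4'-triacetate
Product: 3 5,4'-di-O-acetylapigenin (7-hydroxyl free)
Conditions: PhSH, imidazole (cat.), NMP, 0 °C → rt
Reagents that add atoms: none
Why: Chemoselective thiolysis (acyl transfer to thiophenolate) of the most activated aryl ester; the 7-phenoxide is the best leaving group because it is para to the C4 carbonyl, and this is the established selective 7-O-deacetylation of peracetylated flavones.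

Step 3
Reactants: 3 5,4'-di-O-acetylapigenin
Product: 4 5,4'-di-O-acetyl-7-O-(methoxymethyl)apigenin
Conditions: MOMCl, i-Pr2NEt, CH2Cl2, 0 °C → rt
Reagents that add atoms: chloromethyl methyl ether, COCCl
Why: O-alkylation of the acidic 7-phenol with an alpha-chloro ether (acetal protection); the amine base leaves the two aryl acetates in place.

Step 4
Reactants: 4 5,4'-di-O-acetyl-7-O-(methoxymethyl)apigenin
Product: 6 5,4'-di-O-benzyl-7-O-(methoxymethyl)apigenin, via 7-O-(methoxymethyl)apigenin 5 (not isolated)
Conditions: K2CO3, MeOH–THF, rt; evaporate; BnBr, K2CO3, Bu4NI (cat.), DMF, 60 °C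
Reagents that add atoms: benzyl bromide, BrCc1ccccc1
Why: Methanolysis of the aryl acetates followed by Williamson etherification in the same flask; warming in DMF is needed for the chelated 5-hydroxyl, and the acetal is stable to carbonate.

Step 5
Reactants: 6 5,4'-di-O-benzyl-7-O-(methoxymethyl)apigenin
Product: 7 5-(benzyloxy)-2-[4-(benzyloxy)phenyl]-8-iodo-7-(methoxymethoxy)-4H-chromen-4-one
Conditions: NIS, TFA (10 mol%), MeCN, 0 °C → rt, dark
Reagents that add atoms: N-iodosuccinimide, O=C1CCC(=O)N1I
Why: Electrophilic aromatic iodination; fully O-alkylated 5,7-dioxygenated flavones react at C8, whereas C6 lies between two alkoxy groups and ring E is deactivated by conjugation with the pyranone. Catalytic acid in an aprotic solvent should spare the acetal.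

Step 6
Reactants: 7 8-iodoflavone
Product: 9 5-(benzyloxy)-2-[4-(benzyloxy)phenyl]-8-ethynyl-7-(methoxymethoxy)-4H-chromen-4-one, via trimethylsilylalkyne 8 (not isolated)
Conditions: Me3SiC≡CH, PdCl2(PPh3)2 (5 mol%), CuI (10 mol%), Et3N, DMF, 60 °C; then K2CO3, MeOH, rt
Reagents that add atoms: ethynyltrimethylsilane, C#C[Si](C)(C)C
Why: Sonogashira coupling; a linear sp partner is the least demanding nucleophile for a di-ortho-substituted aryl iodide, and methanolic carbonate then removes the silyl group without affecting the flavone.

Step 7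
Reactants: 9 8-ethynylflavone
Product: 10 5-(benzyloxy)-2-[4-(benzyloxy)phenyl]-7-(methoxymethoxy)-8-[(E)-2-(4,4,5,5-tetramethyl-1,3,2-dioxaborolan-2-yl)ethenyl]-4H-chromen-4-one
Conditions: HBpin, Cy2BH (10 mol%), THF, rt
Reagents that add atoms: pinacolborane, CC1(C)OBOC1(C)C
Why: Dialkylborane-catalysed hydroboration of a terminal alkyne with pinacolborane; syn addition with boron on the terminal carbon gives the (E)-alkenylboronate, and a neutral borane should leave the vinylogous ester carbonyl alone.

Step 8
Reactants: 11 5-fluororesorcinol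
Product: 12 2-fluoro-4,6-dihydroxybenzaldehyde
Conditions: POCl3, DMF, MeCN, 0 °C → rt; then H2O, 50 °C
Reagents that add atoms: N,N-dimethylformamide, CN(C)C=O; water, O
Why: Vilsmeier–Haack formylation; resorcinols react para to one hydroxyl and ortho to the other, not at the crowded position between the two, which places the aldehyde next to fluorine.

Step 9
Reactants: 12 2-fluoro-4,6-dihydroxybenzaldehyde
Product: 13 2,4-bis(benzyloxy)-6-fluorobenzaldehyde
Conditions: BnBr, K2CO3, DMF, rt
Reagents that add atoms: benzyl bromide, BrCc1ccccc1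
Why: Williamson etherification of both phenols; room temperature keeps the phenoxides from displacing the aldehyde-activated fluoride.

Step 10
Reactants: 13 2,4-bis(benzyloxy)-6-fluorobenzaldehyde
Product: 14 2,4-bis(benzyloxy)-6-fluorobenzoic acid
Conditions: NaClO2, NaH2PO4, 2-methyl-2-butene, t-BuOH–THF–H2O, 0 °C → rt
Reagents that add atoms: sodium chlorite, [Na+].[O-]Cl=O
Why: Pinnick oxidation; the alkene scavenger removes hypochlorous acid before it can chlorinate the electron-rich ring.

Step 11
Reactants: 14 2,4-bis(benzyloxy)-6-fluorobenzoic acid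
Product: 15 2,4-bis(benzyloxy)-6-fluorobenzoyl chloride
Conditions: (COCl)2, DMF (cat.), CH2Cl2, 0 °C → rt; evaporate
Reagents that add atoms: oxalyl chloride, O=C(Cl)C(=O)Cl
Why: Acid chloride formation through the chloroiminium catalyst; the product is used directly after evaporation.

Step 12
Reactants: 10 (E)-alkenylboronate; 16 1-(benzyloxy)-4-bromobenzene; 15 2,4-bis(benzyloxy)-6-fluorobenzoyl chloride
Product: 19 (2R,3R)-1-[2,4-bis(benzyloxy)-6-fluorophenyl]-3-[4-(benzyloxy)phenyl]-2-(Fl)-3-(4,4,5,5-tetramethyl-1,3,2-dioxaborolan-2-yl)propan-1-one (anti), via 4-(benzyloxy)phenyllithium 17 (not isolated), via lithium boron ate complex 18 (not isolated)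
Conditions: 16, t-BuLi (2 equiv), Et2O, −78 °C; add slowly to 10, THF, −78 °C → rt; then Ni(cod)2 (10 mol%), (S,S)-N,N'-dimethyl-1,2-diphenylethane-1,2-diamine (12 mol%), 15, THF, 0 °C → rt
Reagents that add atoms: tert-butyllithium, [Li]C(C)(C)C (supplies the lithium of 17 and 18 only; no atom of it remains in 19)
Why: Proposed new method: aryllithium 17 from bromine–lithium exchange adds to boron of 10 to give ate complex 18; oxidative addition of 15 to zerovalent nickel gives an aroyl complex of divalent nickel that binds the alkene of 18 and triggers 1,2-shift of the ring B aryl group from boron to C2 anti to the metal, and reductive elimination from the alkyl(acyl)nickel forms C3–C4 and returns zerovalent nickel. The closest known reactions are the nickel-catalysed conjunctive coupling of alkenylboron ate complexes with acid chlorides and the palladium-catalysed enantio- and diastereoselective conjunctive coupling of beta-substituted alkenylboronates with aryl triflates; the combination of a beta-aryl alkenylboronate, an aryl migrating group and a di-ortho-substituted aroyl chloride has not been shown. No ring is closed. C2 and C3 arise in one stereospecific anti addition across the (E)-alkene, so the anti relative configuration follows from alkene geometry and the absolute configuration from the alkene face chosen by the diamine-bound nickel; the (S,S) ligand is written by analogy, its sense must be confirmed on a model styrenylboronate, and the (R,R) ligand is used if it proves opposite. Three selectivities are needed: 17 must add to boron and not to the flavone carbonyl C4f, which the vacant boron orbital, −78 °C, slow addition of one equivalent and the vinylogous-ester character of C4f next to the peri benzyloxy group should secure; the metallate shift must outrun direct boron-to-nickel transfer of the alkenyl or aryl group; and 15 must not acylate 18 without nickel, which its two ortho substituents disfavour.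

Step 13
Reactants: 19 anti beta-boryl ketone
Product: 20 (2S,3R)-1-[2,4-bis(benzyloxy)-6-fluorophenyl]-3-[4-(benzyloxy)phenyl]-2-(Fl)-3-hydroxypropan-1-one (anti)
Conditions: H2O2 (30% aq), pH 7 phosphate buffer, THF, 0 °C → rt
Reagents that add atoms: hydrogen peroxide, OO
Why: Oxidation of the C–B bond through a peroxoborate with 1,2-migration of carbon from boron to oxygen, which proceeds with retention at the future C2; neutral buffering avoids retro-aldol cleavage and epimerisation alpha to the ketone.

Step 14
Reactants: 20 anti beta-hydroxy ketone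
Product: 21 (2R,3S)-5,7-bis(benzyloxy)-2-[4-(benzyloxy)phenyl]-3-(Fl)chroman-4-one (2,3-trans)
Conditions: K2CO3, DMF, 0 °C → rt
Reagents that add atoms: none
Why: Intramolecular nucleophilic aromatic substitution: the alkoxide adds to the fluorine-bearing carbon ortho to the ketone (six-membered ring through a Meisenheimer adduct) and fluoride leaves. The two benzyloxy groups are meta to fluorine and do not deactivate that carbon. The C2–O bond is untouched, so C2 keeps its configuration, and any epimerisation at C3 converges on the trans isomer.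

Step 15
Reactants: 21 protected flavanone–flavone
Product: 22 (2R,3S)-5,7-bis(benzyloxy)-2-[4-(benzyloxy)phenyl]-3-{5-(benzyloxy)-2-[4-(benzyloxy)phenyl]-7-hydroxy-4-oxo-4H-chromen-8-yl}chroman-4-one
Conditions: HCl (1.25 M in MeOH), THF, 40 °C
Reagents that add atoms: none
Why: Acid-catalysed acetal exchange removes the methoxymethyl group; benzyl ethers are stable and the trans flavanone is the thermodynamic isomer under acid.

Step 16
Reactants: 22 O7f phenol
Product: 23 sodium (2R,3S)-flavanone–flavone 7f-sulfate with five benzyl ethers
Conditions: SO3·pyridine, pyridine, 45 °C; then aq NaHCO3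
Reagents that add atoms: sulfur trioxide–pyridine complex, O=S(=O)([O-])[n+]1ccccc1; sodium hydrogencarbonate, [Na+].OC([O-])=O
Why: O-sulfonation of the only free phenol by an amine–SO3 complex; the weakly basic medium spares ring C, and exchange to the sodium salt removes the amine, which would otherwise retard the hydrogenolysis.

Step 17
Reactants: 23 sodium sulfate salt
Product: 24 target, (2R,3S)-naringenin-(3→8f)-apigenin 7f-O-(hydrogen sulfate)
Conditions: H2 (1 atm), Pd/C (10%), THF–MeOH, rt; filter; aq HCl (1.0 equiv), 0 °C; C18 desalting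
Reagents that add atoms: none
Why: Hydrogenolysis of five benzyl ethers under neutral conditions, which aryl sulfate salts, the flavone alkene and the benzylic C2–O1 bond should tolerate at atmospheric pressure if the reaction is stopped at the calculated uptake; one equivalent of acid in the cold gives the hydrogen sulfate form.

## Compound list

1 | apigenin | O=c1cc(-c2ccc(O)cc2)oc2cc(O)cc(O)c12 | starting material
2 | apigenin 5,7,4'-triacetate | O=c1cc(-c2ccc(OC(C)=O)cc2)oc2cc(OC(C)=O)cc(OC(C)=O)c12 | intermediate
3 | 5,4'-di-O-acetylapigenin | O=c1cc(-c2ccc(OC(C)=O)cc2)oc2cc(O)cc(OC(C)=O)c12 | intermediate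
4 | 5,4'-di-O-acetyl-7-O-(methoxymethyl)apigenin | O=c1cc(-c2ccc(OC(C)=O)cc2)oc2cc(OCOC)cc(OC(C)=O)c12 | intermediate
5 | 7-O-(methoxymethyl)apigenin | O=c1cc(-c2ccc(O)cc2)oc2cc(OCOC)cc(O)c12 | intermediate (not isolated)
6 | 5-(benzyloxy)-2-[4-(benzyloxy)phenyl]-7-(methoxymethoxy)-4H-chromen-4-one | O=c1cc(-c2ccc(OCc3ccccc3)cc2)oc2cc(OCOC)cc(OCc3ccccc3)c12 | intermediate
7 | 5-(benzyloxy)-2-[4-(benzyloxy)phenyl]-8-iodo-7-(methoxymethoxy)-4H-chromen-4-one | O=c1cc(-c2ccc(OCc3ccccc3)cc2)oc2c(I)c(OCOC)cc(OCc3ccccc3)c12 | intermediate
8 | 5-(benzyloxy)-2-[4-(benzyloxy)phenyl]-7-(methoxymethoxy)-8-[(trimethylsilyl)ethynyl]-4H-chromen-4-one | O=c1cc(-c2ccc(OCc3ccccc3)cc2)oc2c(C#C[Si](C)(C)C)c(OCOC)cc(OCc3ccccc3)c12 | intermediate (not isolated)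
9 | 5-(benzyloxy)-2-[4-(benzyloxy)phenyl]-8-ethynyl-7-(methoxymethoxy)-4H-chromen-4-one | O=c1cc(-c2ccc(OCc3ccccc3)cc2)oc2c(C#C)c(OCOC)cc(OCc3ccccc3)c12 | intermediate
10 | 5-(benzyloxy)-2-[4-(benzyloxy)phenyl]-7-(methoxymethoxy)-8-[(E)-2-(4,4,5,5-tetramethyl-1,3,2-dioxaborolan-2-yl)ethenyl]-4H-chromen-4-one | CC1(C)OB(/C=C/c2c(OCOC)cc(OCc3ccccc3)c3c(=O)cc(-c4ccc(OCc5ccccc5)cc4)oc23)OC1(C)C | intermediate
11 | 5-fluororesorcinol | Oc1cc(O)cc(F)c1 | starting material
12 | 2-fluoro-4,6-dihydroxybenzaldehyde | O=Cc1c(F)cc(O)cc1O | intermediate
13 | 2,4-bis(benzyloxy)-6-fluorobenzaldehyde | O=Cc1c(F)cc(OCc2ccccc2)cc1OCc1ccccc1 | intermediate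
14 | 2,4-bis(benzyloxy)-6-fluorobenzoic acid | O=C(O)c1c(F)cc(OCc2ccccc2)cc1OCc1ccccc1 | intermediate
15 | 2,4-bis(benzyloxy)-6-fluorobenzoyl chloride | O=C(Cl)c1c(F)cc(OCc2ccccc2)cc1OCc1ccccc1 | intermediate
16 | 1-(benzyloxy)-4-bromobenzene | Brc1ccc(OCc2ccccc2)cc1 | starting material
17 | 4-(benzyloxy)phenyllithium | [Li]c1ccc(OCc2ccccc2)cc1 | intermediate (not isolated)
18 | lithium [4-(benzyloxy)phenyl][(E)-2-(Fl)ethenyl](pinacolato)borate | [Li+].CC1(C)O[B-](/C=C/c2c(OCOC)cc(OCc3ccccc3)c3c(=O)cc(-c4ccc(OCc5ccccc5)cc4)oc23)(c2ccc(OCc3ccccc3)cc2)OC1(C)C | intermediate (not isolated)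
19 | (2R,3R)-1-[2,4-bis(benzyloxy)-6-fluorophenyl]-3-[4-(benzyloxy)phenyl]-2-(Fl)-3-(4,4,5,5-tetramethyl-1,3,2-dioxaborolan-2-yl)propan-1-one | CC1(C)OB(OC1(C)C)[C@@H](c1ccc(OCc2ccccc2)cc1)[C@@H](C(=O)c1c(F)cc(OCc2ccccc2)cc1OCc1ccccc1)c1c(OCOC)cc(OCc2ccccc2)c2c(=O)cc(-c3ccc(OCc4ccccc4)cc3)oc12 | intermediate
20 | (2S,3R)-1-[2,4-bis(benzyloxy)-6-fluorophenyl]-3-[4-(benzyloxy)phenyl]-2-(Fl)-3-hydroxypropan-1-one | O[C@@H](c1ccc(OCc2ccccc2)cc1)[C@@H](C(=O)c1c(F)cc(OCc2ccccc2)cc1OCc1ccccc1)c1c(OCOC)cc(OCc2ccccc2)c2c(=O)cc(-c3ccc(OCc4ccccc4)cc3)oc12 | intermediate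
21 | (2R,3S)-5,7-bis(benzyloxy)-2-[4-(benzyloxy)phenyl]-3-(Fl)chroman-4-one | O=C1c2c(OCc3ccccc3)cc(OCc3ccccc3)cc2O[C@@H](c2ccc(OCc3ccccc3)cc2)[C@@H]1c1c(OCOC)cc(OCc2ccccc2)c2c(=O)cc(-c3ccc(OCc4ccccc4)cc3)oc12 | intermediate
22 | (2R,3S)-5,7-bis(benzyloxy)-2-[4-(benzyloxy)phenyl]-3-{5-(benzyloxy)-2-[4-(benzyloxy)phenyl]-7-hydroxy-4-oxo-4H-chromen-8-yl}chroman-4-one | O=C1c2c(OCc3ccccc3)cc(OCc3ccccc3)cc2O[C@@H](c2ccc(OCc3ccccc3)cc2)[C@@H]1c1c(O)cc(OCc2ccccc2)c2c(=O)cc(-c3ccc(OCc4ccccc4)cc3)oc12 | intermediate
23 | sodium 5-(benzyloxy)-2-[4-(benzyloxy)phenyl]-8-{(2R,3S)-5,7-bis(benzyloxy)-2-[4-(benzyloxy)phenyl]-4-oxochroman-3-yl}-4-oxo-4H-chromen-7-yl sulfate | O=C1c2c(OCc3ccccc3)cc(OCc3ccccc3)cc2O[C@@H](c2ccc(OCc3ccccc3)cc2)[C@@H]1c1c(OS(=O)(=O)[O-])cc(OCc2ccccc2)c2c(=O)cc(-c3ccc(OCc4ccccc4)cc3)oc12.[Na+] | intermediate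
24 | 8-[(2R,3S)-5,7-dihydroxy-2-(4-hydroxyphenyl)-4-oxochroman-3-yl]-5-hydroxy-2-(4-hydroxyphenyl)-4-oxo-4H-chromen-7-yl hydrogen sulfate | O=C1c2c(O)cc(O)cc2O[C@@H](c2ccc(O)cc2)[C@@H]1c1c(OS(=O)(=O)O)cc(O)c2c(=O)cc(-c3ccc(O)cc3)oc12 | target

## Step count and least certain steps

Total: 17 steps. Longest linear sequence: 13 steps (steps 1 to 7 and 12 to 17, from apigenin); the ring A branch (steps 8 to 11) joins at step 12.

**1. Step 12 (key step, proposed new method).**
- What may go wrong: addition of the aryllithium to the flavone carbonyl in competition with ate-complex formation; direct boron-to-nickel transfer leading to simple ketone formation in place of the metallate shift; slow alkene binding at the congested beta-aryl position; poor facial selectivity with this ligand class.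
- Fallback (known chemistry): it sets out from acid chloride 15 and iodide 7 and comes back at 21. Me2CuLi converts 15 into the methyl ketone 1-[2,4-bis(benzyloxy)-6-fluorophenyl]ethan-1-one F1. Palladium-catalysed alpha-arylation of F1 with 7 (Pd2(dba)3, XPhos, K3PO4, toluene) gives the deoxybenzoin 1-[2,4-bis(benzyloxy)-6-fluorophenyl]-2-(Fl)ethan-1-one F2, which already contains the C3–C8f bond. Soft enolisation (MgBr2·OEt2, i-Pr2NEt) and C-acylation with commercial 4-(benzyloxy)benzoyl chloride gives the 2-aryl-1,3-diketone F3. Noyori transfer hydrogenation with RuCl(p-cymene)[(R,R)-TsDPEN] and HCO2H–Et3N reduces the unhindered ring B ketone, the ring A ketone being shielded by two ortho substituents, to the (R)-carbinol F4 as a mixture at the labile neighbouring carbon. The K2CO3 conditions of step 14 then close ring C and, because C3 is enolisable, funnel both epimers to the trans isomer 21.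

**2. Step 14.**
- What may go wrong: retro-aldol cleavage of the alkoxide before it displaces fluoride, or base-induced opening of the product to a chalcone; either erodes the configuration at C2.
- Fallback: it sets out from aldehyde 13 and boronate 10 and comes back at 21, closing ring C through the ring A oxygen under acid so that no alkoxide is formed. Displacement of the fluoride of 13 by sodium allyloxide gives 2-(allyloxy)-4,6-bis(benzyloxy)benzaldehyde F5. Pinnick oxidation gives the acid F6 and oxalyl chloride the acid chloride F7. The coupling of step 12 with 10 and 17 gives the allyloxy analogue of 19, F8, and oxidation as in step 13 gives the hydroxy ketone F9. Pd(PPh3)4 and morpholine remove the allyl group to give the phenol F10. PPTS in CH2Cl2 then ionises the para-benzyloxybenzylic alcohol, and the phenol captures the cation trans to the C3 substituent, so that C3 relays its configuration to C2 and 21 results.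

**3. Step 16.**
- What may go wrong: incomplete sulfation of a phenol flanked by the C8f substituent, and hydrolysis of the sulfate salt during handling and chromatography.
- Fallback: it sets out from 22 and comes back at 24, carrying the sulfate as a neutral diester. 2,2,2-Trichloroethyl chlorosulfate with DMAP and Et3N gives the aryl trichloroethyl sulfate F11, which can be purified on silica. Pd/C with HCO2NH4 in MeOH then removes the five benzyl ethers and the trichloroethyl group in one operation, and acidification as in step 17 gives 24.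

**4. Step 7.**
- What may go wrong: reduction of the flavone carbonyl or conjugate hydroboration of ring F by the borane, or double hydroboration of the alkyne.
- Fallback: it sets out from iodide 7 and comes back at 10, bypassing 8 and 9. A Heck–Mizoroki reaction of 7 with vinylboronic acid pinacol ester (Pd[P(t-Bu)3]2, i-Pr2NH, toluene, 80 °C) gives the (E)-alkenylboronate directly; no compound outside the route is made (F0).

## Further compounds

F1 | step 12 | 1-[2,4-bis(benzyloxy)-6-fluorophenyl]ethan-1-one | CC(=O)c1c(F)cc(OCc2ccccc2)cc1OCc1ccccc1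
F2 | step 12 | 1-[2,4-bis(benzyloxy)-6-fluorophenyl]-2-{5-(benzyloxy)-2-[4-(benzyloxy)phenyl]-7-(methoxymethoxy)-4-oxo-4H-chromen-8-yl}ethan-1-one | O=C(Cc1c(OCOC)cc(OCc2ccccc2)c2c(=O)cc(-c3ccc(OCc4ccccc4)cc3)oc12)c1c(F)cc(OCc2ccccc2)cc1OCc1ccccc1
F3 | step 12 | 1-[2,4-bis(benzyloxy)-6-fluorophenyl]-3-[4-(benzyloxy)phenyl]-2-{5-(benzyloxy)-2-[4-(benzyloxy)phenyl]-7-(methoxymethoxy)-4-oxo-4H-chromen-8-yl}propane-1,3-dione (C2 configurationally labile) | O=C(c1ccc(OCc2ccccc2)cc1)C(C(=O)c1c(F)cc(OCc2ccccc2)cc1OCc1ccccc1)c1c(OCOC)cc(OCc2ccccc2)c2c(=O)cc(-c3ccc(OCc4ccccc4)cc3)oc12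
F4 | step 12 | (3R)-1-[2,4-bis(benzyloxy)-6-fluorophenyl]-3-[4-(benzyloxy)phenyl]-2-{5-(benzyloxy)-2-[4-(benzyloxy)phenyl]-7-(methoxymethoxy)-4-oxo-4H-chromen-8-yl}-3-hydroxypropan-1-one (mixture at C2) | O[C@@H](c1ccc(OCc2ccccc2)cc1)C(C(=O)c1c(F)cc(OCc2ccccc2)cc1OCc1ccccc1)c1c(OCOC)cc(OCc2ccccc2)c2c(=O)cc(-c3ccc(OCc4ccccc4)cc3)oc12
F5 | step 14 | 2,4-bis(benzyloxy)-6-(prop-2-en-1-yloxy)benzaldehyde | O=Cc1c(OCC=C)cc(OCc2ccccc2)cc1OCc1ccccc1
F6 | step 14 | 2,4-bis(benzyloxy)-6-(prop-2-en-1-yloxy)benzoic acid | O=C(O)c1c(OCC=C)cc(OCc2ccccc2)cc1OCc1ccccc1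
F7 | step 14 | 2,4-bis(benzyloxy)-6-(prop-2-en-1-yloxy)benzoyl chloride | O=C(Cl)c1c(OCC=C)cc(OCc2ccccc2)cc1OCc1ccccc1
F8 | step 14 | (2R,3R)-1-[2,4-bis(benzyloxy)-6-(prop-2-en-1-yloxy)phenyl]-3-[4-(benzyloxy)phenyl]-2-{5-(benzyloxy)-2-[4-(benzyloxy)phenyl]-7-(methoxymethoxy)-4-oxo-4H-chromen-8-yl}-3-(4,4,5,5-tetramethyl-1,3,2-dioxaborolan-2-yl)propan-1-one | CC1(C)OB(OC1(C)C)[C@@H](c1ccc(OCc2ccccc2)cc1)[C@@H](C(=O)c1c(OCC=C)cc(OCc2ccccc2)cc1OCc1ccccc1)c1c(OCOC)cc(OCc2ccccc2)c2c(=O)cc(-c3ccc(OCc4ccccc4)cc3)oc12
F9 | step 14 | (2S,3R)-1-[2,4-bis(benzyloxy)-6-(prop-2-en-1-yloxy)phenyl]-3-[4-(benzyloxy)phenyl]-2-{5-(benzyloxy)-2-[4-(benzyloxy)phenyl]-7-(methoxymethoxy)-4-oxo-4H-chromen-8-yl}-3-hydroxypropan-1-one | O[C@@H](c1ccc(OCc2ccccc2)cc1)[C@@H](C(=O)c1c(OCC=C)cc(OCc2ccccc2)cc1OCc1ccccc1)c1c(OCOC)cc(OCc2ccccc2)c2c(=O)cc(-c3ccc(OCc4ccccc4)cc3)oc12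
F10 | step 14 | (2S,3R)-1-[2,4-bis(benzyloxy)-6-hydroxyphenyl]-3-[4-(benzyloxy)phenyl]-2-{5-(benzyloxy)-2-[4-(benzyloxy)phenyl]-7-(methoxymethoxy)-4-oxo-4H-chromen-8-yl}-3-hydroxypropan-1-one | O[C@@H](c1ccc(OCc2ccccc2)cc1)[C@@H](C(=O)c1c(O)cc(OCc2ccccc2)cc1OCc1ccccc1)c1c(OCOC)cc(OCc2ccccc2)c2c(=O)cc(-c3ccc(OCc4ccccc4)cc3)oc12
F11 | step 16 | 5-(benzyloxy)-2-[4-(benzyloxy)phenyl]-8-{(2R,3S)-5,7-bis(benzyloxy)-2-[4-(benzyloxy)phenyl]-4-oxochroman-3-yl}-4-oxo-4H-chromen-7-yl 2,2,2-trichloroethyl sulfate | O=C1c2c(OCc3ccccc3)cc(OCc3ccccc3)cc2O[C@@H](c2ccc(OCc3ccccc3)cc2)[C@@H]1c1c(OS(=O)(=O)OCC(Cl)(Cl)Cl)cc(OCc2ccccc2)c2c(=O)cc(-c3ccc(OCc4ccccc4)cc3)oc12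
F0 | step 7 | none | none
A1 | alternative 1 | (2R,3S)-5,7-bis(benzyloxy)-2-[4-(benzyloxy)phenyl]-3-{2-[4-(benzyloxy)phenyl]-7-hydroxy-4-oxo-5-[(triisopropylsilyl)oxy]-4H-chromen-8-yl}chroman-4-one | O=C1c2c(OCc3ccccc3)cc(OCc3ccccc3)cc2O[C@@H](c2ccc(OCc3ccccc3)cc2)[C@@H]1c1c(O)cc(O[Si](C(C)C)(C(C)C)C(C)C)c2c(=O)cc(-c3ccc(OCc4ccccc4)cc3)oc12
A2 | alternative 1 | (2R,3S)-5,7-bis(benzyloxy)-2-[4-(benzyloxy)phenyl]-3-{2,6-dihydroxy-3-iodo-4-[(triisopropylsilyl)oxy]phenyl}chroman-4-one | O=C1c2c(OCc3ccccc3)cc(OCc3ccccc3)cc2O[C@@H](c2ccc(OCc3ccccc3)cc2)[C@@H]1c1c(O)cc(O[Si](C(C)C)(C(C)C)C(C)C)c(I)c1O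
A3 | alternative 1 | 1-(benzyloxy)-4-ethynylbenzene | C#Cc1ccc(OCc2ccccc2)cc1
A4 | alternative 2 | (2S,3R)-1-{4-(benzyloxy)-2-fluoro-6-[(triisopropylsilyl)oxy]phenyl}-3-[4-(benzyloxy)phenyl]-2-{2,6-bis(methoxymethoxy)-4-[(triisopropylsilyl)oxy]phenyl}-3-hydroxypropan-1-one | O[C@@H](c1ccc(OCc2ccccc2)cc1)[C@@H](C(=O)c1c(F)cc(OCc2ccccc2)cc1O[Si](C(C)C)(C(C)C)C(C)C)c1c(OCOC)cc(O[Si](C(C)C)(C(C)C)C(C)C)cc1OCOC
A5 | alternative 2 | 1-{4-(benzyloxy)-2-fluoro-6-[(triisopropylsilyl)oxy]phenyl}-2-diazoethan-1-one | [N-]=[N+]=CC(=O)c1c(F)cc(OCc2ccccc2)cc1O[Si](C(C)C)(C(C)C)C(C)C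
A6 | alternative 2 | [3,5-bis(methoxymethoxy)phenoxy]triisopropylsilane | COCOc1cc(OCOC)cc(O[Si](C(C)C)(C(C)C)C(C)C)c1
A7 | alternative 2 | 4-(benzyloxy)benzaldehyde | O=Cc1ccc(OCc2ccccc2)cc1
A8 | alternative 3 | 2-[4-(benzyloxy)phenyl]-8-{2-[(tert-butyldimethylsilyl)oxy]ethyl}-5-hydroxy-7-[(triisopropylsilyl)oxy]-4H-chromen-4-one | O=c1cc(-c2ccc(OCc3ccccc3)cc2)oc2c(CCO[Si](C)(C)C(C)(C)C)c(O[Si](C(C)C)(C(C)C)C(C)C)cc(O)c12
A9 | alternative 3 | 2-[4-(benzyloxy)phenyl]-6-{4-[(tert-butyldimethylsilyl)oxy]-1-diazo-2-oxobutyl}-4H-pyran-4-one | O=c1cc(-c2ccc(OCc3ccccc3)cc2)oc(C(=[N+]=[N-])C(=O)CCO[Si](C)(C)C(C)(C)C)c1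
A10 | alternative 3 | (ethynyloxy)triisopropylsilane | C#CO[Si](C(C)C)(C(C)C)C(C)C
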